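**Plan**

- Numbering: ring A from the pentanoyl-bearing carbon C1, ring B from the bridge carbon C1'. The retrosynthesis first cuts the two aryl–acyl bonds (C3'–CO on ring B, C1–CO on ring A). It then cuts ring B at C4'–C5', C1'–C6' and C3'–C4' into a 2-(arylmethyl)-3-alkoxycyclobutenone and 1-methoxypropyne, the four-membered ring into ketene and an ynol ether, and finally the CH2–C(sp) bond.
- Enabling feature: ring B is a phloroglucinol with oxygen at C2', C4' and C6'. Its only O-methyl (C6') lies between the bridge carbon C1' and the methyl-bearing C5', and C3' is open. A vinylketene supplying C1'(CH2Ar)–C2'(OR)–C3'H2 plus the C4' carbonyl, and an ynol ether supplying C5'(Me)–C6'(OMe), map onto this ring atom for atom.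
- Forward: ring A is present from the start (2,4,6-trihydroxytoluene). It receives benzyl ethers, the bridge carbon by formylation, and a bromine that marks C1. The bridge is extended to an ethoxyalkyne, ketene closes the cyclobutenone, and the benzannulation closes ring B.
- Endgame: bromine–lithium exchange places the pentanoyl group on ring A, the last free aromatic carbon (C3') takes the butanoyl group, and hydrogenolysis frees five phenols while the C6' methyl ether stays.
- Stereochemistry: the target has no stereocentre, so none has to be set.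

Key step: step 10

Remark: ketene is taken to be generated on demand by pyrolysis of acetone and led into the reaction as a gas.

**Route**

Step 1
Reactants: 1 2-methylbenzene-1,3,5-triol (2,4,6-trihydroxytoluene)
Product: 2 1,3,5-tris(benzyloxy)-2-methylbenzene
Conditions: BnBr (3.6 equiv), K2CO3, DMF, 0 °C → rt
Reagents that add atoms: benzyl bromide, BrCc1ccccc1
Why: Williamson etherification of the three phenoxides; the dipolar aprotic medium favours O- over C-benzylation of the phloroglucinol core.

Step 2
Reactants: 2 1,3,5-tris(benzyloxy)-2-methylbenzene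
Product: 3 2,4,6-tris(benzyloxy)-3-methylbenzaldehyde
Conditions: POCl3, DMF, 0 °C → rt; then ice-water
Reagents that add atoms: N,N-dimethylformamide, CN(C)C=O; water, O
Why: Vilsmeier–Haack formylation of a trialkoxyarene whose two free positions are equivalent by symmetry; the aldehyde deactivates the ring against a second formylation.

Step 3
Reactants: 3 2,4,6-tris(benzyloxy)-3-methylbenzaldehyde
Product: 4 2,4,6-tris(benzyloxy)-3-bromo-5-methylbenzaldehyde
Conditions: NBS, MeCN, 0 °C → rt, dark
Reagents that add atoms: N-bromosuccinimide, O=C1CCC(=O)N1Br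
Why: electrophilic aromatic bromination at the single remaining ring CH, which is ortho to two benzyloxy groups, para to the third and meta to the aldehyde; the bromine marks the carbon that later carries the pentanoyl group.

Step 4
Reactants: 4 2,4,6-tris(benzyloxy)-3-bromo-5-methylbenzaldehyde
Product: 5 [2,4,6-tris(benzyloxy)-3-bromo-5-methylphenyl]methanol
Conditions: NaBH4, THF/MeOH, 0 °C
Reagents that add atoms: none
Why: hydride reduction of the aldehyde; aryl bromide and benzyl ethers are inert to NaBH4.

Step 5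
Reactants: 5 [2,4,6-tris(benzyloxy)-3-bromo-5-methylphenyl]methanol
Product: 6 1,3,5-tris(benzyloxy)-2-bromo-4-(bromomethyl)-6-methylbenzene
Conditions: PBr3, Et2O, 0 °C; crude used at once
Reagents that add atoms: phosphorus tribromide, BrP(Br)Br
Why: bromide displaces the phosphite ester of the benzylic alcohol (SN2); the ring bromine tempers ionisation of this trialkoxybenzyl bromide, which is still taken on without purification.

Step 6
Reactants: 6 1,3,5-tris(benzyloxy)-2-bromo-4-(bromomethyl)-6-methylbenzene; 7 ethoxyethyne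
Product: 9 1,3,5-tris(benzyloxy)-2-bromo-4-(3-ethoxyprop-2-yn-1-yl)-6-methylbenzene, via lithium ethoxyacetylide 8 (not isolated)
Conditions: 7 (1.5 equiv), n-BuLi (1.4 equiv), THF, −78 °C; then 6, DMPU, −78 → 0 °C
Reagents that add atoms: none
Why: SN2 alkylation of a lithium alkoxyacetylide by a benzylic bromide, the classical entry to 1-alkoxy-1-alkynes; the aryl bromide does not react with the acetylide.

Step 7
Reactants: 9 1,3,5-tris(benzyloxy)-2-bromo-4-(3-ethoxyprop-2-yn-1-yl)-6-methylbenzene
Product: 10 3-ethoxy-2-{[2,4,6-tris(benzyloxy)-3-bromo-5-methylphenyl]methyl}cyclobut-2-en-1-one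
Conditions: ketene (gas, excess), CH2Cl2, 0 °C → rt
Reagents that add atoms: ketene, C=C=O
Why: (2+2) cycloaddition of ketene to an ynol ether; the alkyne carbon remote from oxygen bonds to the ketene carbonyl carbon, giving the 2-substituted 3-ethoxycyclobutenone as known for 1-ethoxypropyne.

Step 8
Reactants: 10 3-ethoxy-2-{[2,4,6-tris(benzyloxy)-3-bromo-5-methylphenyl]methyl}cyclobut-2-en-1-one
Product: 11 3-(benzyloxy)-2-{[2,4,6-tris(benzyloxy)-3-bromo-5-methylphenyl]methyl}cyclobut-2-en-1-one
Conditions: BnOH (10 equiv), TsOH·H2O (5 mol %), toluene, 5 Å MS, 40 °C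
Reagents that add atoms: benzyl alcohol, OCc1ccccc1
Why: acid-catalysed addition–elimination exchange of the alkoxy group of a vinylogous ester, driven by excess benzyl alcohol and uptake of ethanol; benzyl is needed because an ethyl ether could not later be cleaved beside the C6' methyl ether.

Step 9
Reactants: 12 2-chloro-1,1-dimethoxyethane
Product: 14 1-methoxyprop-1-yne, via sodium methoxyacetylide 13 (not isolated)
Conditions: NaNH2 (3 equiv), liq. NH3, −33 °C; then MeI, −33 °C; distillation
Reagents that add atoms: iodomethane, CI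
Why: twofold elimination (methanol, then HCl) with NaNH2 gives the sodium alkoxyacetylide as in the standard methoxyacetylene preparation, and C-methylation follows the established synthesis of 1-alkoxy-1-alkynes.

Step 10
Reactants: 11 3-(benzyloxy)-2-{[2,4,6-tris(benzyloxy)-3-bromo-5-methylphenyl]methyl}cyclobut-2-en-1-one; 14 1-methoxyprop-1-yne
Product: 19 5-(benzyloxy)-3-methoxy-2-methyl-4-{[2,4,6-tris(benzyloxy)-3-bromo-5-methylphenyl]methyl}phenol, via vinylketene 15 (not isolated), via vinylcyclobutenone 16 (not isolated), via dienylketene 17 (not isolated), via cyclohexadienone 18 (not isolated)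
Conditions: 14 (3 equiv), toluene, sealed tube, 80 °C then 120 °C
Reagents that add atoms: none
Why: Heating breaks the C1–C4 bond of 11 by four-electron electrocyclic opening to vinylketene 15, whose ketene C=C adds ynol ether 14 in a (2+2) cycloaddition to vinylcyclobutenone 16; a second four-electron opening gives dienylketene 17, and tautomerisation of cyclohexadienone 18 delivers phenol 19. The closest known reaction is the Danheiser benzannulation of cyclobutenones with alkoxyalkynes, whose second ring opening always takes place on a 3-alkoxycyclobutenone, so the vinylogous ester 11 is expected to open as well, if only towards the upper end of the usual temperature range. Ring B, the only ring formed, is assembled by the (2+2) step (C4'–C5' and C1'–C6') and closed by a thermal disrotatory six-electron electrocyclisation of 17 (C3'–C4'), possible because the ketene and the benzyloxyvinyl group sit cis on the central alkene and the other isomer can revert through 16. No stereocentre is created in 19, since the racemic quaternary carbon of 16 becomes the planar C1'. The selectivity needed is the regiochemistry of the ketene–alkyne addition, and the polarisation of 14 secures it: the methyl-bearing carbon, remote from oxygen, attacks the ketene carbonyl carbon, which puts methyl at C5' next to the new hydroxyl and methoxy at C6' next to the bridge. Excess 14 keeps the first-formed phenol from being acylated by 15, and the ring A bromine and the benzyl ethers are spectators.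

Step 11
Reactants: 19 5-(benzyloxy)-3-methoxy-2-methyl-4-{[2,4,6-tris(benzyloxy)-3-bromo-5-methylphenyl]methyl}phenol
Product: 20 1,3,5-tris(benzyloxy)-2-{[4,6-bis(benzyloxy)-2-methoxy-3-methylphenyl]methyl}-4-bromo-6-methylbenzene
Conditions: BnBr, K2CO3, DMF, rt
Reagents that add atoms: benzyl bromide, BrCc1ccccc1
Why: Williamson etherification of the only free phenol, so that no acidic proton is present in the metalation and all five benzyl ethers can be removed together at the end.

Step 12
Reactants: 20 1,3,5-tris(benzyloxy)-2-{[4,6-bis(benzyloxy)-2-methoxy-3-methylphenyl]methyl}-4-bromo-6-methylbenzene; 21 N-methoxy-N-methylpentanamide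
Product: 23 1-[2,4,6-tris(benzyloxy)-3-{[4,6-bis(benzyloxy)-2-methoxy-3-methylphenyl]methyl}-5-methylphenyl]pentan-1-one, via aryllithium 22 (not isolated)
Conditions: n-BuLi, THF, −78 °C; then 21, −78 → −20 °C; then 1 M HCl
Reagents that add atoms: none
Why: bromine–lithium exchange at −78 °C outruns deprotonation of the benzyl ethers, and the aryllithium, flanked by two alkoxy groups, acylates on the Weinreb amide, whose chelated adduct releases the ketone only on work-up; the pentanoyl group therefore lands exactly on the carbon marked in step 3.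

Step 13
Reactants: 23 1-[2,4,6-tris(benzyloxy)-3-{[4,6-bis(benzyloxy)-2-methoxy-3-methylphenyl]methyl}-5-methylphenyl]pentan-1-one; 24 butanoic acid
Product: 26 1-[2,4,6-tris(benzyloxy)-3-{[2,4-bis(benzyloxy)-3-butanoyl-6-methoxy-5-methylphenyl]methyl}-5-methylphenyl]pentan-1-one, via mixed anhydride 25 (not isolated)
Conditions: 24, (CF3CO)2O, CH2Cl2, 0 °C → rt
Reagents that add atoms: none
Why: Friedel–Crafts acylation through the acyl trifluoroacetate at C3', the only unsubstituted aromatic carbon left and activated by two ortho and one para alkoxy group; no metal Lewis acid is present, so the benzyl and methyl ethers should survive.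

Step 14
Reactants: 26 1-[2,4,6-tris(benzyloxy)-3-{[2,4-bis(benzyloxy)-3-butanoyl-6-methoxy-5-methylphenyl]methyl}-5-methylphenyl]pentan-1-one
Product: 27 1-[3-({3-butanoyl-2,4-dihydroxy-6-methoxy-5-methylphenyl}methyl)-2,4,6-trihydroxy-5-methylphenyl]pentan-1-one (CNP0210501.0)
Conditions: H2 (1 atm), 10% Pd/C, EtOAc/MeOH, rt
Reagents that add atoms: none
Why: catalytic hydrogenolysis of the five benzyl aryl ethers; the methyl ether, the diarylmethane and the two aryl ketones, which become chelated by ortho-hydroxyls as they are unveiled, are expected to persist under neutral conditions.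

**Compound list**

1 | 2-methylbenzene-1,3,5-triol (2,4,6-trihydroxytoluene) | Cc1c(O)cc(O)cc1O | starting material
2 | 1,3,5-tris(benzyloxy)-2-methylbenzene | Cc1c(OCc2ccccc2)cc(OCc2ccccc2)cc1OCc1ccccc1 | intermediate
3 | 2,4,6-tris(benzyloxy)-3-methylbenzaldehyde | O=Cc1c(OCc2ccccc2)cc(OCc2ccccc2)c(C)c1OCc1ccccc1 | intermediate
4 | 2,4,6-tris(benzyloxy)-3-bromo-5-methylbenzaldehyde | O=Cc1c(OCc2ccccc2)c(Br)c(OCc2ccccc2)c(C)c1OCc1ccccc1 | intermediate
5 | [2,4,6-tris(benzyloxy)-3-bromo-5-methylphenyl]methanol | OCc1c(OCc2ccccc2)c(Br)c(OCc2ccccc2)c(C)c1OCc1ccccc1 | intermediate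
6 | 1,3,5-tris(benzyloxy)-2-bromo-4-(bromomethyl)-6-methylbenzene | BrCc1c(OCc2ccccc2)c(Br)c(OCc2ccccc2)c(C)c1OCc1ccccc1 | intermediate
7 | ethoxyethyne | C#COCC | starting material
8 | lithium ethoxyacetylide | [Li]C#COCC | intermediate
9 | 1,3,5-tris(benzyloxy)-2-bromo-4-(3-ethoxyprop-2-yn-1-yl)-6-methylbenzene | CCOC#CCc1c(OCc2ccccc2)c(Br)c(OCc2ccccc2)c(C)c1OCc1ccccc1 | intermediate
10 | 3-ethoxy-2-{[2,4,6-tris(benzyloxy)-3-bromo-5-methylphenyl]methyl}cyclobut-2-en-1-one | CCOC1=C(Cc2c(OCc3ccccc3)c(Br)c(OCc3ccccc3)c(C)c2OCc2ccccc2)C(=O)C1 | intermediate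
11 | 3-(benzyloxy)-2-{[2,4,6-tris(benzyloxy)-3-bromo-5-methylphenyl]methyl}cyclobut-2-en-1-one | O=C1CC(OCc2ccccc2)=C1Cc1c(OCc2ccccc2)c(Br)c(OCc2ccccc2)c(C)c1OCc1ccccc1 | intermediate
12 | 2-chloro-1,1-dimethoxyethane | COC(CCl)OC | starting material
13 | sodium methoxyacetylide | [Na]C#COC | intermediate
14 | 1-methoxyprop-1-yne | CC#COC | intermediate
15 | 3-(benzyloxy)-2-{[2,4,6-tris(benzyloxy)-3-bromo-5-methylphenyl]methyl}buta-1,3-dien-1-one | O=C=C(Cc1c(OCc2ccccc2)c(Br)c(OCc2ccccc2)c(C)c1OCc1ccccc1)C(=C)OCc1ccccc1 | intermediate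
16 | 4-[1-(benzyloxy)ethenyl]-3-methoxy-2-methyl-4-{[2,4,6-tris(benzyloxy)-3-bromo-5-methylphenyl]methyl}cyclobut-2-en-1-one (racemic) | CC1=C(OC)C(Cc2c(OCc3ccccc3)c(Br)c(OCc3ccccc3)c(C)c2OCc2ccccc2)(C(=C)OCc2ccccc2)C1=O | intermediate
17 | (3E)-5-(benzyloxy)-3-methoxy-2-methyl-4-{[2,4,6-tris(benzyloxy)-3-bromo-5-methylphenyl]methyl}hexa-1,3,5-trien-1-one | O=C=C(C)/C(OC)=C(/Cc1c(OCc2ccccc2)c(Br)c(OCc2ccccc2)c(C)c1OCc1ccccc1)C(=C)OCc1ccccc1 | intermediate
18 | 5-(benzyloxy)-3-methoxy-2-methyl-4-{[2,4,6-tris(benzyloxy)-3-bromo-5-methylphenyl]methyl}cyclohexa-2,4-dien-1-one | CC1=C(OC)C(Cc2c(OCc3ccccc3)c(Br)c(OCc3ccccc3)c(C)c2OCc2ccccc2)=C(OCc2ccccc2)CC1=O | intermediate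
19 | 5-(benzyloxy)-3-methoxy-2-methyl-4-{[2,4,6-tris(benzyloxy)-3-bromo-5-methylphenyl]methyl}phenol | COc1c(C)c(O)cc(OCc2ccccc2)c1Cc1c(OCc2ccccc2)c(Br)c(OCc2ccccc2)c(C)c1OCc1ccccc1 | intermediate
20 | 1,3,5-tris(benzyloxy)-2-{[4,6-bis(benzyloxy)-2-methoxy-3-methylphenyl]methyl}-4-bromo-6-methylbenzene | COc1c(C)c(OCc2ccccc2)cc(OCc2ccccc2)c1Cc1c(OCc2ccccc2)c(Br)c(OCc2ccccc2)c(C)c1OCc1ccccc1 | intermediate
21 | N-methoxy-N-methylpentanamide | CCCCC(=O)N(C)OC | starting material
22 | {2,4,6-tris(benzyloxy)-3-{[4,6-bis(benzyloxy)-2-methoxy-3-methylphenyl]methyl}-5-methylphenyl}lithium | [Li]c1c(OCc2ccccc2)c(C)c(OCc2ccccc2)c(Cc2c(OCc3ccccc3)cc(OCc3ccccc3)c(C)c2OC)c1OCc1ccccc1 | intermediate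
23 | 1-[2,4,6-tris(benzyloxy)-3-{[4,6-bis(benzyloxy)-2-methoxy-3-methylphenyl]methyl}-5-methylphenyl]pentan-1-one | CCCCC(=O)c1c(OCc2ccccc2)c(C)c(OCc2ccccc2)c(Cc2c(OCc3ccccc3)cc(OCc3ccccc3)c(C)c2OC)c1OCc1ccccc1 | intermediate
24 | butanoic acid | CCCC(=O)O | starting material
25 | butanoic trifluoroacetic anhydride | CCCC(=O)OC(=O)C(F)(F)F | intermediate
26 | 1-[2,4,6-tris(benzyloxy)-3-{[2,4-bis(benzyloxy)-3-butanoyl-6-methoxy-5-methylphenyl]methyl}-5-methylphenyl]pentan-1-one | CCCCC(=O)c1c(OCc2ccccc2)c(C)c(OCc2ccccc2)c(Cc2c(OCc3ccccc3)c(C(=O)CCC)c(OCc3ccccc3)c(C)c2OC)c1OCc1ccccc1 | intermediate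
27 | 1-[3-({3-butanoyl-2,4-dihydroxy-6-methoxy-5-methylphenyl}methyl)-2,4,6-trihydroxy-5-methylphenyl]pentan-1-one | CCCCC(=O)c1c(O)c(C)c(O)c(Cc2c(O)c(C(=O)CCC)c(O)c(C)c2OC)c1O | target

**Step count and risks**

Total step count: 14. Longest linear sequence: 13 (steps 1–8 and 10–14; step 9 is a one-step side branch).

Steps most likely to fail:

1. Step 10. The four-electron opening of the vinylogous ester in 11 may lag behind dimerisation of the ketene, O-acylation of the product phenol by the ketene and slow thermal loss of 14, so that ring B closes in poor conversion. The fallback gives up the annulation and joins two preformed rings through the methylene bridge; it sets out from 1 and comes back to the route at 27.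
   - Friedel–Crafts C-acylation of 1 with pentanoyl chloride and AlCl3 in nitrobenzene should give 1-(2,4,6-trihydroxy-3-methylphenyl)pentan-1-one F1.
   - The same reaction with butanoyl chloride should give 1-(2,4,6-trihydroxy-3-methylphenyl)butan-1-one F2.
   - One equivalent of dimethyl sulfate with K2CO3 in acetone should methylate F2 at the unchelated hydroxyl para to the acyl group, giving 1-(2,6-dihydroxy-4-methoxy-3-methylphenyl)butan-1-one F3.
   - Aminomethylation of F1 at its single free ring carbon (aqueous formaldehyde, dimethylamine, ethanol) should give the Mannich base 1-{3-[(dimethylamino)methyl]-2,4,6-trihydroxy-5-methylphenyl}pentan-1-one F4.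
   - Heating F4 with F3 in dioxane should expel dimethylamine; the ortho-quinone methide would be captured by the only free ring carbon of F3 to give 27 directly.

2. Step 8. The acid-catalysed exchange may stall at equilibrium, or benzyl alcohol may open the strained ring in a retro-Claisen sense. The fallback replaces the equilibrium by an irreversible O-alkylation; it sets out from 10 and comes back at 11. Dilute HCl in THF should hydrolyse the enol ether to the vinylogous acid 3-hydroxy-2-{[2,4,6-tris(benzyloxy)-3-bromo-5-methylphenyl]methyl}cyclobut-2-en-1-one F5. A Mitsunobu reaction (benzyl alcohol, PPh3, diisopropyl azodicarboxylate, THF) should then benzylate it on oxygen to give 11.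

3. Step 13. Protonation of ring B at the bridge-bearing carbon may expel the ring A benzyl cation (cleavage or scrambling of the diarylmethane), and trifluoroacetic acid may loosen benzyl ethers before the hindered C3' is acylated. The fallback builds the butanoyl group in three non-acidic operations; it sets out from 23 and comes back at 26.
   - Vilsmeier–Haack formylation (POCl3, DMF) at C3' should give 2,6-bis(benzyloxy)-4-methoxy-3-methyl-5-{[2,4,6-tris(benzyloxy)-3-methyl-5-pentanoylphenyl]methyl}benzaldehyde F6.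
   - Addition of n-PrMgBr in THF at −78 °C should give the racemic carbinol 1-[2,4,6-tris(benzyloxy)-3-{[2,4-bis(benzyloxy)-3-(1-hydroxybutyl)-6-methoxy-5-methylphenyl]methyl}-5-methylphenyl]pentan-1-one F7; the doubly ortho-substituted ring A ketone is shielded from addition.
   - Dess–Martin periodinane should oxidise F7 to 26.

**Further compounds**

F1 | step 10 | 1-(2,4,6-trihydroxy-3-methylphenyl)pentan-1-one | CCCCC(=O)c1c(O)cc(O)c(C)c1O
F2 | step 10 | 1-(2,4,6-trihydroxy-3-methylphenyl)butan-1-one | CCCC(=O)c1c(O)cc(O)c(C)c1O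
F3 | step 10 | 1-(2,6-dihydroxy-4-methoxy-3-methylphenyl)butan-1-one | CCCC(=O)c1c(O)cc(OC)c(C)c1O
F4 | step 10 | 1-{3-[(dimethylamino)methyl]-2,4,6-trihydroxy-5-methylphenyl}pentan-1-one | CCCCC(=O)c1c(O)c(CN(C)C)c(O)c(C)c1O
F5 | step 8 | 3-hydroxy-2-{[2,4,6-tris(benzyloxy)-3-bromo-5-methylphenyl]methyl}cyclobut-2-en-1-one | O=C1CC(O)=C1Cc1c(OCc2ccccc2)c(Br)c(OCc2ccccc2)c(C)c1OCc1ccccc1
F6 | step 13 | 2,6-bis(benzyloxy)-4-methoxy-3-methyl-5-{[2,4,6-tris(benzyloxy)-3-methyl-5-pentanoylphenyl]methyl}benzaldehyde | CCCCC(=O)c1c(OCc2ccccc2)c(C)c(OCc2ccccc2)c(Cc2c(OCc3ccccc3)c(C=O)c(OCc3ccccc3)c(C)c2OC)c1OCc1ccccc1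
F7 | step 13 | 1-[2,4,6-tris(benzyloxy)-3-{[2,4-bis(benzyloxy)-3-(1-hydroxybutyl)-6-methoxy-5-methylphenyl]methyl}-5-methylphenyl]pentan-1-one (racemic) | CCCCC(=O)c1c(OCc2ccccc2)c(C)c(OCc2ccccc2)c(Cc2c(OCc3ccccc3)c(C(O)CCC)c(OCc3ccccc3)c(C)c2OC)c1OCc1ccccc1
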